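(The constants used here belong to no real substance; the run is a simulation.)

Tuesday's flask cannot bring its whole electrophile to target at the quick rate, since each coupling sets free one acid and what is charged to bind that acid stands at 0.500 of the electrophile.

| flask | electrophile | free base | protonated nucleophile | time |
|---|---|---|---|---|
| Friday's | 0.050 M (fed, over 25 s) | 1.00 equiv | 0.800 equiv | 10 min |
| Tuesday's | 0.050 M (fed, over 25 s) | 0.500 equiv | 0.800 equiv | 10 min |

    nucleophile + acid set free ⇌ protonated nucleophile, settled at all times (K1 = 6300 L mol⁻¹)
    acid set free + free base ⇌ salt of the base, settled at all times (K2 = 1.2 × 10⁵ L mol⁻¹)
    electrophile + nucleophile → acid set free + target (k3 = 0.50 L mol⁻¹ s⁻¹)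
    electrophile ⇌ dormant form (K4 = 0.27, k4 = 0.0021 s⁻¹)
    nucleophile + target ⇌ idle adduct, settled at all times (K5 = 14 L mol⁻¹)

- part of the electrophile that has reacted at the end, Friday's
- part of the electrophile that has reacted at the end, Tuesday's
- what raising the equivalents of free base from its lowest to its highest value here does to the part of the electrophile that has reacted (changes below 5 percentage points count as none) (no change / it falls / it rises)

- what is said of target includes idle adduct
- what has gone from electrophile into another species counts as reacted, even if it can come back
- run time (Friday's): 10 min

I follow one molecule of electrophile through its forks and bracket the answer. Each coupling adds one acid to the flask and removes one nucleophile that could hold acid, so acid and sites meet when the coupled share equals 25.0 % on Tuesday's and 50.0 % on Friday's. This share, half the equivalents of free base, I call the knee. On Tuesday's the half-life of nucleophile by the coupling alone, with the other charges counted as if wholly there at once, is 0.46 min, shorter than the 10 min allowed, so I let the flask reach its knee. An uncoupled molecule then has a second fork: it sits as dormant form with chance 21.3 %, and on Tuesday's that balance, taken by itself, relaxes with a half-life of 1.17 min. Knee plus that chance of the remainder gives a floor of 40.9 % for Tuesday's and 60.6 % for Friday's.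

Past the knee, free acid equals twice the excess coupled share, and it leaves a trickle of nucleophile, so the excess grows as the square root of time. I hold protonated nucleophile and free electrophile at their knee values, which is generous, and the excess comes to 12.2 % on Tuesday's and 7.34 % on Friday's. The ceilings are then 50.5 % and 66.4 %.

The forecast gives 64 % for Friday's and 48 % for Tuesday's and says of more free base that it rises, reasoning that “Each coupling consumes one nucleophile and releases one acid, which protonates another”.

The simulation gives 64.2 % on Friday's and 48.4 % on Tuesday's, inside both brackets; with more free base it rises by 16 percentage points.

Tuesday's target ends at 34.2 %, past its knee of 25.0 %, with 0.0860 % of the free base, the limiting reagent, still free. The main reason for the gap between Friday's and Tuesday's is their difference in equivalents of free base, and the parking of acid as salt of the base is a part of how that difference acts: with the parking struck out, the gap falls from 16 points to 0 points.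

In a neighbouring flask, the same as Tuesday's but with 0.120 equiv of free base, the knee drops to 6.00 %, and the same reckoning brackets the answer between 26.0 % and 38.4 %; the simulation gives 36.5 % for that flask.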